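## Analysis of the target

Eryvarin Q (19, C25H26O5) is a 2-arylbenzofuran-3-carbaldehyde. Ring A (C3a to C7a) and the furan ring C (O1, C2, C3) form the benzofuran. C2 carries ring B (2,4-dihydroxy-5-prenylphenyl, C1′ to C6′), C3 the formyl carbon, C6 a hydroxyl and C7 a prenyl group. There is no stereocentre, so the problem is one of connectivity, regiochemistry and chemoselectivity.

The feature that decides the strategy is the three-carbon unit C2–C3–CHO. Ring B sits on C2, but ring A (through C3a) and the formyl carbon both sit on C3. This is the 1,2-diaryl pattern of an isoflavonoid, one 1,2-shift away from the 1,3-diaryl pattern of a chalcone.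

The two prenyl groups lie in different surroundings: C7 between O1 and the 6-OH, C5′ beside the 4′-OH only. A late double prenylation of the free polyphenol could not tell the open positions apart, so each prenyl has to travel with its ring.

The sensitive groups narrow the reagents. ortho-Prenylphenols close to 2,2-dimethylchromans in strong acid and are attacked by electrophilic oxidants (peracids, trivalent iodine or thallium, quinones). Hydrogenation is excluded, and the free triphenol is air-sensitive in base.

Any open-chain precursor holds two ortho oxygens and two carbonyl carbons. Three ring closures compete (isoflavone, 3-aroylbenzofuran, target), so the order in which the phenols are unmasked is part of the design.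

## Retrosynthetic reasoning

**19 to 18.** Only the two O–allyl bonds of ring B are cut. Allyl ethers survive strong base, alkaline peroxide, Lewis acid and dilute mineral acid, and they fall to zerovalent palladium without acid, hydride or oxidant. They also keep the ortho oxygen of ring B silent while ring C is closed, which rules out the isoflavone.

**18 to 15 (key disconnection).** Ring C is opened at O1–C2 and the C2–C3 bond is cut, so that the aroyl carbon of ring B returns to the carbon that becomes the formyl group. This leads back through hemiketal 17 and keto aldehyde 16 to the trans-epoxy ketone 15, a chalcone oxide. Forward, one operation has to achieve four things: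
- open the epoxide at the carbon next to ring A;
- shift the aroyl group onto that carbon, which creates the C2–C3 bond and the formyl group;
- free the ortho oxygen of ring A;
- close O1–C2 and aromatise.

The cut is made here because it turns the isoflavonoid connectivity into the chalcone connectivity, which a single aldol condensation assembles. The same shift could be triggered by trivalent iodine or thallium oxidants on 14, but these would attack the four isolated alkenes. The epoxide route needs only a nucleophilic oxidant and acid.

**15 to 14.** The oxirane oxygen is removed to give the (E)-chalcone 14. The forward epoxidation must touch only the enone among five C=C bonds. A nucleophilic (conjugate) epoxidation does this by polarity.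

**14 to 7 + 13.** The enone C=C bond is cut into aldehyde 7 (ring A with its prenyl and two acid-labile MOM ethers) and methyl ketone 13 (ring B with its prenyl and two allyl ethers). All 25 skeletal carbons are joined in one convergent base-mediated condensation. The orthogonal protecting sets (acid-labile on ring A, palladium-labile on ring B) are fixed here.

**7 to 5 to 2 to 1.** The formyl and the prenyl group of ring A are removed in turn. Forward, the two MOM ethers of 2 direct lithiation first between them (aryllithium 4, alkylated by prenyl bromide 3) and then ortho to one of them (aryllithium 6, formylated). The "between two oxygens" prenyl position is thus set by direction, not by separating isomers.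

**13 to 11 to 9 to 8.** The acetyl and the prenyl group of ring B are replaced by bromine, leading to the symmetric 4,6-dibromoresorcinol 8. Forward, two successive bromine–lithium exchanges (aryllithiums 10 and 12) install prenyl (from 3) and acetyl at the two positions para to one oxygen and ortho to the other. The 5′-prenyl pattern is thus fixed by the bromines.

## Alternatives that were turned down

**Alternative 1:** the textbook route. Disconnection: the C3–CHO bond, then ring C by alkyne annulation. Forward: Sonogashira coupling of an ortho-iodophenol (ring A) with an arylacetylene (ring B), 5-endo cycloisomerisation to the 2-arylbenzofuran A1, then Vilsmeier–Haack formylation at C3. Turned down for three reasons: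
- the iodophenol and the ethynyl arene each need their own multi-step, prenyl-compatible synthesis;
- three C–C bond formations are spent in series on a C3 unit that a rearrangement delivers at once;
- the chloroiminium/HCl medium of the formylation meets two prenyl groups and acetal protecting groups, and C3 must compete with C3′ of ring B (between two oxygens) and C5 of ring A.

**Alternative 2:** the lactone-level precursor. The target is the open form of the lactol of a coumestan. Disconnection: add the 2′-O–C(formyl) bond and raise the formyl carbon to the acid level, giving coumestan A2. Forward key step: half-reduction of the lactone of A2 (suitably protected) with a hindered aluminium hydride at low temperature, then ring-chain opening. Turned down for three reasons: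
- the precursor is more complex than the product (a fourth ring and a higher oxidation level);
- the usual coumestan closures (oxidative C–O cyclisation of 3-aryl-4-hydroxycoumarins with divalent copper or quinones, or acid condensations) do not tolerate ortho-prenylphenols;
- an aryl lactone that opens to aldehyde plus phenoxide is easily over-reduced.

**Alternative 3:** a union of two carbons of like polarity. Disconnection: C3–C3a. Forward: conjugate addition of a ring A phenol to an aryl ynal gives the β-aryloxy enal A3. A dehydrogenative C–H/C–H cyclisation then follows, with Pd(OAc)2 (divalent palladium) and a stoichiometric oxidant, or at an anode. The regiochemistry is attractive: O1–C2 is fixed beforehand and ring A has only one free ortho C–H. It was turned down for three reasons: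
- the oxidant, or the anode, would engage the two trisubstituted prenyl alkenes (allylic C–H activation, Wacker-type attack, radical-cation formation) and the electron-rich rings before the electron-poor enal carbon;
- the ynal needs its own synthesis;
- no close model carries prenyl groups through such a step.

Key step: step 9

Remark on the chemistry: 1, 3 and 8 are taken as commercial; the target is made as the open hydroxy-aldehyde tautomer drawn in the SMILES; racemic 15 suffices because its stereocentres are erased in step 9.

## Route

Step 1
Reactants: 1 resorcinol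
Product: 2 1,3-bis(methoxymethoxy)benzene
Conditions: NaH, MOMCl, DMF, 0 °C to rt
Reagents that add atoms: chloromethyl methyl ether (MOMCl), COCCl
Why: Double Williamson etherification of the bis-phenoxide; the MOM ethers serve as directing groups for both lithiations and as the acid-labile protection of ring A.

Step 2
Reactants: 2 1,3-bis(methoxymethoxy)benzene; 3 prenyl bromide (1-bromo-3-methylbut-2-ene)
Product: 5 1,3-bis(methoxymethoxy)-2-(3-methylbut-2-en-1-yl)benzene, via aryllithium 4 (not isolated)
Conditions: n-BuLi, THF, 0 °C to rt; then CuBr·SMe2 (10 mol%), 3, −78 °C to rt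
Reagents that add atoms: none
Why: Directed ortho-metalation; both OMOM groups direct lithiation to the carbon between them, and the aryl nucleophile, relayed through catalytic monovalent copper, displaces the primary allylic bromide at its α-carbon to give the linear prenyl group.

Step 3
Reactants: 5 1,3-bis(methoxymethoxy)-2-(3-methylbut-2-en-1-yl)benzene
Product: 7 2,4-bis(methoxymethoxy)-3-(3-methylbut-2-en-1-yl)benzaldehyde, via aryllithium 6 (not isolated)
Conditions: n-BuLi, TMEDA, THF, −20 to 0 °C; then DMF, −78 °C to rt; H2O
Reagents that add atoms: N,N-dimethylformamide (DMF), CN(C)C=O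
Why: Second directed ortho-metalation; the only ring positions ortho to an OMOM group are the two symmetry-equivalent ones, so one aldehyde results after formylation and aqueous collapse of the adduct.

Step 4
Reactants: 8 4,6-dibromobenzene-1,3-diol
Product: 9 1,5-dibromo-2,4-bis(prop-2-en-1-yloxy)benzene
Conditions: allyl bromide, K2CO3, DMF, 50 °C
Reagents that add atoms: allyl bromide (3-bromoprop-1-ene), C=CCBr
Why: Williamson etherification; the allyl ethers are inert to every later base, peroxide and acid and are removed only by zerovalent palladium.

Step 5
Reactants: 9 1,5-dibromo-2,4-bis(prop-2-en-1-yloxy)benzene; 3 prenyl bromide (1-bromo-3-methylbut-2-ene)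
Product: 11 1-bromo-5-(3-methylbut-2-en-1-yl)-2,4-bis(prop-2-en-1-yloxy)benzene, via aryllithium 10 (not isolated)
Conditions: n-BuLi (1.0 equiv), THF, −78 °C; then CuBr·SMe2 (10 mol%), 3, −78 to 0 °C
Reagents that add atoms: none
Why: Bromine–lithium exchange is faster than any deprotonation at −78 °C and stops after one exchange, since a second would build a dianion; the two bromines are equivalent, so no regiochemical question arises, and copper-catalysed allylic substitution gives the prenyl arene.

Step 6
Reactants: 11 1-bromo-5-(3-methylbut-2-en-1-yl)-2,4-bis(prop-2-en-1-yloxy)benzene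
Product: 13 1-[5-(3-methylbut-2-en-1-yl)-2,4-bis(prop-2-en-1-yloxy)phenyl]ethan-1-one, via aryllithium 12 (not isolated)
Conditions: n-BuLi, THF, −78 °C; then MeC(O)N(OMe)Me, −78 to 0 °C; H2O
Reagents that add atoms: N-methoxy-N-methylacetamide, CON(C)C(C)=O
Why: Second bromine–lithium exchange followed by Weinreb ketone synthesis; the chelated tetrahedral adduct prevents over-addition and releases the methyl ketone on aqueous work-up.

Step 7
Reactants: 7 2,4-bis(methoxymethoxy)-3-(3-methylbut-2-en-1-yl)benzaldehyde; 13 1-[5-(3-methylbut-2-en-1-yl)-2,4-bis(prop-2-en-1-yloxy)phenyl]ethan-1-one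
Product: 14 (E)-3-[2,4-bis(methoxymethoxy)-3-(3-methylbut-2-en-1-yl)phenyl]-1-[5-(3-methylbut-2-en-1-yl)-2,4-bis(prop-2-en-1-yloxy)phenyl]prop-2-en-1-one
Conditions: KOH, EtOH–THF–H2O, rt
Reagents that add atoms: none
Why: Claisen–Schmidt condensation of a non-enolisable aldehyde with a methyl ketone; E1cB dehydration gives the (E)-enone, and MOM and allyl ethers are stable to hydroxide.

Step 8
Reactants: 14 the (E)-chalcone
Product: 15 rac-{(2R,3S)-3-[2,4-bis(methoxymethoxy)-3-(3-methylbut-2-en-1-yl)phenyl]oxiran-2-yl}[5-(3-methylbut-2-en-1-yl)-2,4-bis(prop-2-en-1-yloxy)phenyl]methanone (trans)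
Conditions: 30% aq. H2O2, NaOH, MeOH–THF, 0 °C to rt
Reagents that add atoms: hydrogen peroxide, OO
Why: Weitz–Scheffer nucleophilic epoxidation; the hydroperoxide anion adds only to the electron-poor enone, so the two prenyl and two allyl alkenes are left alone, and the (E)-enone gives the trans epoxide as a racemate whose two stereocentres are erased in step 9. The crude epoxide is carried on without chromatography on acidic silica.

Step 9
Reactants: 15 the trans-epoxy ketone
Product: 18 6-hydroxy-7-(3-methylbut-2-en-1-yl)-2-[5-(3-methylbut-2-en-1-yl)-2,4-bis(prop-2-en-1-yloxy)phenyl]-1-benzofuran-3-carbaldehyde, via keto aldehyde 16 (not isolated), via cyclic hemiketal 17 (not isolated)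
Conditions: BF3·OEt2 (0.3 equiv), CH2Cl2, −30 to 0 °C; then THF, 3 M aq. HCl, 45 °C (same flask)
Reagents that add atoms: none
Why: BF3 opens the epoxide at the C–O bond next to ring A, where the cation is stabilised by the ortho and para OMOM groups, and the aroyl group migrates to that carbon while the alkoxide collapses to the formyl group (Meinwald rearrangement with 1,2-acyl shift), giving keto aldehyde 16 with the 1,2-diaryl connectivity of the target. The closest known reaction types are the Lewis-acid rearrangement of chalcone oxides to 2-formyl deoxybenzoins and the acid-mediated cyclodehydration of 2-(2-hydroxyaryl) 1,3-dicarbonyl compounds to benzofurans. Dilute HCl then hydrolyses the two MOM acetals of ring A; the freed ortho hydroxyl adds to the aryl ketone in a 5-exo-trig closure (O1–C2) to hemiketal 17, which ionises to a 2-aryl oxocarbenium ion and loses H3 to give the aromatic furan. No stereocentre is created that survives: those of 15, 16 and 17 all end as sp2 carbons. Acyl rather than hydride migration is needed and is the normal course for chalcone oxides. Closure of the ring B oxygen onto the formyl group (isoflavone) is excluded because that oxygen is an allyl ether stable to both acids. Closure of the ring A oxygen onto the formyl carbon gives a lactol that reverts in the aqueous medium, while dehydration of 17 is driven by the cation stabilised by the 2,4-dialkoxyaryl group, so the 2-aryl-3-formyl isomer should drain the equilibrium. Hydroalkoxylation of the prenyl groups is held back by using dilute acid at moderate temperature for only as long as acetal hydrolysis needs.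

Step 10
Reactants: 18 the bis-allyl ether
Product: 19 eryvarin Q, 2-[2,4-dihydroxy-5-(3-methylbut-2-en-1-yl)phenyl]-6-hydroxy-7-(3-methylbut-2-en-1-yl)-1-benzofuran-3-carbaldehyde
Conditions: Pd(PPh3)4 (5 mol%), K2CO3, MeOH, 40 °C, under argon
Reagents that add atoms: none
Why: Tsuji–Trost deallylation; zerovalent palladium ionises the two aryl allyl ethers to π-allyl complexes that are captured by methanol/methoxide, under conditions without acid, hydride or oxidant, so the prenyl groups, the aldehyde and the phenols should persist.

## Compound list

1 | resorcinol (benzene-1,3-diol) | Oc1cccc(O)c1 | starting material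
2 | 1,3-bis(methoxymethoxy)benzene | COCOc1cccc(OCOC)c1 | intermediate
3 | prenyl bromide (1-bromo-3-methylbut-2-ene) | CC(C)=CCBr | starting material
4 | [2,6-bis(methoxymethoxy)phenyl]lithium | [Li]c1c(OCOC)cccc1OCOC | intermediate (not isolated)
5 | 1,3-bis(methoxymethoxy)-2-(3-methylbut-2-en-1-yl)benzene | COCOc1cccc(OCOC)c1CC=C(C)C | intermediate
6 | [2,4-bis(methoxymethoxy)-3-(3-methylbut-2-en-1-yl)phenyl]lithium | [Li]c1ccc(OCOC)c(CC=C(C)C)c1OCOC | intermediate (not isolated)
7 | 2,4-bis(methoxymethoxy)-3-(3-methylbut-2-en-1-yl)benzaldehyde | O=Cc1ccc(OCOC)c(CC=C(C)C)c1OCOC | intermediate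
8 | 4,6-dibromobenzene-1,3-diol | Oc1cc(O)c(Br)cc1Br | starting material
9 | 1,5-dibromo-2,4-bis(prop-2-en-1-yloxy)benzene | C=CCOc1cc(OCC=C)c(Br)cc1Br | intermediate
10 | [5-bromo-2,4-bis(prop-2-en-1-yloxy)phenyl]lithium | [Li]c1cc(Br)c(OCC=C)cc1OCC=C | intermediate (not isolated)
11 | 1-bromo-5-(3-methylbut-2-en-1-yl)-2,4-bis(prop-2-en-1-yloxy)benzene | C=CCOc1cc(OCC=C)c(CC=C(C)C)cc1Br | intermediate
12 | [5-(3-methylbut-2-en-1-yl)-2,4-bis(prop-2-en-1-yloxy)phenyl]lithium | [Li]c1cc(CC=C(C)C)c(OCC=C)cc1OCC=C | intermediate (not isolated)
13 | 1-[5-(3-methylbut-2-en-1-yl)-2,4-bis(prop-2-en-1-yloxy)phenyl]ethan-1-one | CC(=O)c1cc(CC=C(C)C)c(OCC=C)cc1OCC=C | intermediate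
14 | (E)-3-[2,4-bis(methoxymethoxy)-3-(3-methylbut-2-en-1-yl)phenyl]-1-[5-(3-methylbut-2-en-1-yl)-2,4-bis(prop-2-en-1-yloxy)phenyl]prop-2-en-1-one | O=C(/C=C/c1ccc(OCOC)c(CC=C(C)C)c1OCOC)c1cc(CC=C(C)C)c(OCC=C)cc1OCC=C | intermediate
15 | rac-{(2R,3S)-3-[2,4-bis(methoxymethoxy)-3-(3-methylbut-2-en-1-yl)phenyl]oxiran-2-yl}[5-(3-methylbut-2-en-1-yl)-2,4-bis(prop-2-en-1-yloxy)phenyl]methanone (trans, racemic; one enantiomer drawn) | O=C(c1cc(CC=C(C)C)c(OCC=C)cc1OCC=C)[C@@H]1O[C@H]1c1ccc(OCOC)c(CC=C(C)C)c1OCOC | intermediate
16 | 2-[2,4-bis(methoxymethoxy)-3-(3-methylbut-2-en-1-yl)phenyl]-3-[5-(3-methylbut-2-en-1-yl)-2,4-bis(prop-2-en-1-yloxy)phenyl]-3-oxopropanal (racemic, largely enolised) | O=CC(c1ccc(OCOC)c(CC=C(C)C)c1OCOC)C(=O)c1cc(CC=C(C)C)c(OCC=C)cc1OCC=C | intermediate (not isolated)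
17 | 2,6-dihydroxy-7-(3-methylbut-2-en-1-yl)-2-[5-(3-methylbut-2-en-1-yl)-2,4-bis(prop-2-en-1-yloxy)phenyl]-2,3-dihydro-1-benzofuran-3-carbaldehyde (mixture of racemic diastereomers) | O=CC1c2ccc(O)c(CC=C(C)C)c2OC1(O)c1cc(CC=C(C)C)c(OCC=C)cc1OCC=C | intermediate (not isolated)
18 | 6-hydroxy-7-(3-methylbut-2-en-1-yl)-2-[5-(3-methylbut-2-en-1-yl)-2,4-bis(prop-2-en-1-yloxy)phenyl]-1-benzofuran-3-carbaldehyde | O=Cc1c(-c2cc(CC=C(C)C)c(OCC=C)cc2OCC=C)oc2c(CC=C(C)C)c(O)ccc12 | intermediate
19 | eryvarin Q | CC(C)=CCc1cc(-c2oc3c(CC=C(C)C)c(O)ccc3c2C=O)c(O)cc1O | target

## Step count and risk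

Total step count: 10 (steps 1 to 3 for ring A, steps 4 to 6 for ring B, steps 7 to 10 after the union). Longest linear sequence: 7 steps (1, 2, 3, 7, 8, 9, 10; the ring B branch is equally long).

**Step 9 (key step).** Three processes can go wrong:
- closure of the ring A oxygen onto the formyl carbon, followed by dehydration before the lactol reverts, which would give the 2-unsubstituted 3-aroyl isomer;
- acid-induced addition of a freed phenol to the neighbouring prenyl double bond while the MOM groups are hydrolysed;
- loss of the formyl group from 16 by retro-Claisen cleavage.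

The regiochemical argument rests on cation stabilisation by ring B and on the reversibility of the lactol; it has not been tested on this substrate.

Fallback, from 15 back to 18: only the Lewis-acid stage is run and 16 is isolated. K2CO3 in aqueous methanol then removes the formyl group on purpose and gives the deoxybenzoin 2-[2,4-bis(methoxymethoxy)-3-(3-methylbut-2-en-1-yl)phenyl]-1-[5-(3-methylbut-2-en-1-yl)-2,4-bis(prop-2-en-1-yloxy)phenyl]ethan-1-one F1. Dilute HCl in THF cleaves the MOM groups, and the resulting 2-hydroxybenzyl ketone has one carbonyl group and so one mode of closure. It cyclodehydrates to 7-(3-methylbut-2-en-1-yl)-2-[5-(3-methylbut-2-en-1-yl)-2,4-bis(prop-2-en-1-yloxy)phenyl]-1-benzofuran-6-ol F2. Vilsmeier–Haack formylation (POCl3, DMF, 0 °C, then aqueous NaOAc) at C3, the most nucleophilic carbon of a 2-aryl-6-oxybenzofuran, gives 18.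

**Step 8.** The enone is deactivated by donor groups on both rings, so conjugate addition of hydroperoxide may be slow. The very electron-rich epoxide may also open or rearrange during isolation.

Fallback, from 11 and 7 back to 15: aryllithium 12 is generated from 11 as in step 6 and acylated with 2-chloro-N-methoxy-N-methylacetamide to give 2-chloro-1-[5-(3-methylbut-2-en-1-yl)-2,4-bis(prop-2-en-1-yloxy)phenyl]ethan-1-one F3. Darzens condensation of F3 with aldehyde 7 (KOt-Bu, THF–t-BuOH, 0 °C) forms the trans-epoxy ketone 15 directly. The chalcone and the peroxide are bypassed, and the epoxide is made under basic conditions and can be taken into step 9 at once.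

**Step 5.** Possible failures are a second exchange, addition of the aryllithium to the neighbouring allyl ether double bond on warming, and SN2′ attack on 3 giving the reverse-prenyl isomer.

Fallback, from 9 back to 13: the first exchange (aryllithium 10) is quenched at −78 °C with N-methoxy-N-methylacetamide, a faster electrophile, to give 1-[5-bromo-2,4-bis(prop-2-en-1-yloxy)phenyl]ethan-1-one F4. The prenyl group is then introduced by Stille coupling of F4 with tributyl(3-methylbut-2-en-1-yl)stannane (Pd(PPh3)4, DMF, 90 °C). The sp2–sp3 bond is thus made by cross-coupling instead of by alkylation of an organolithium.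

**Step 3.** n-BuLi/TMEDA may deprotonate the doubly activated benzylic-allylic CH2 of the prenyl group, flanked by both OMOM groups, instead of the ring position.

Fallback, from 2 back to 7: bromination of 2 with NBS in MeCN gives 1-bromo-2,4-bis(methoxymethoxy)benzene F5. Lithiation of F5 between the two OMOM groups with LiN(i-Pr)2 (THF, −78 °C) and alkylation with 3 (catalytic CuBr·SMe2) gives 1-bromo-2,4-bis(methoxymethoxy)-3-(3-methylbut-2-en-1-yl)benzene F6. Bromine–lithium exchange on F6 (n-BuLi, −78 °C), which is much faster than any deprotonation, generates aryllithium 6 at the right carbon, and DMF gives 7.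

## Further compounds

F1 | step 9 | 2-[2,4-bis(methoxymethoxy)-3-(3-methylbut-2-en-1-yl)phenyl]-1-[5-(3-methylbut-2-en-1-yl)-2,4-bis(prop-2-en-1-yloxy)phenyl]ethan-1-one | O=C(Cc1ccc(OCOC)c(CC=C(C)C)c1OCOC)c1cc(CC=C(C)C)c(OCC=C)cc1OCC=C
F2 | step 9 | 7-(3-methylbut-2-en-1-yl)-2-[5-(3-methylbut-2-en-1-yl)-2,4-bis(prop-2-en-1-yloxy)phenyl]-1-benzofuran-6-ol | Oc1ccc2cc(-c3cc(CC=C(C)C)c(OCC=C)cc3OCC=C)oc2c1CC=C(C)C
F3 | step 8 | 2-chloro-1-[5-(3-methylbut-2-en-1-yl)-2,4-bis(prop-2-en-1-yloxy)phenyl]ethan-1-one | ClCC(=O)c1cc(CC=C(C)C)c(OCC=C)cc1OCC=C
F4 | step 5 | 1-[5-bromo-2,4-bis(prop-2-en-1-yloxy)phenyl]ethan-1-one | CC(=O)c1cc(Br)c(OCC=C)cc1OCC=C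
F5 | step 3 | 1-bromo-2,4-bis(methoxymethoxy)benzene | Brc1ccc(OCOC)cc1OCOC
F6 | step 3 | 1-bromo-2,4-bis(methoxymethoxy)-3-(3-methylbut-2-en-1-yl)benzene | Brc1ccc(OCOC)c(CC=C(C)C)c1OCOC
A1 | alternative 1 | 2-[2,4-bis(methoxymethoxy)-5-(3-methylbut-2-en-1-yl)phenyl]-6-(methoxymethoxy)-7-(3-methylbut-2-en-1-yl)-1-benzofuran | COCOc1ccc2cc(-c3cc(CC=C(C)C)c(OCOC)cc3OCOC)oc2c1CC=C(C)C
A2 | alternative 2 | 3,9-dihydroxy-2,10-bis(3-methylbut-2-en-1-yl)-6H-[1]benzofuro[3,2-c]chromen-6-one | O=C1Oc2cc(O)c(CC=C(C)C)cc2-c2oc3c(CC=C(C)C)c(O)ccc3c12
A3 | alternative 3 | (Z)-3-[2,4-bis(methoxymethoxy)-5-(3-methylbut-2-en-1-yl)phenyl]-3-[3-(methoxymethoxy)-2-(3-methylbut-2-en-1-yl)phenoxy]prop-2-enal | O=C/C=C(\Oc1cccc(OCOC)c1CC=C(C)C)c1cc(CC=C(C)C)c(OCOC)cc1OCOC
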